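**Retrosynthetic overview**
1. Endgame: acid removes the TBS, tert-butyl and acetonide groups and closes the 6,12-γ-lactone (last ring). Before that, the C8 hydroxyl is acylated with the (R)-acetonide acid 30, and the C1=C2 vinyl group and the C15 aldehyde are both released from one temporary δ-lactone C1(=O)–O–C15 (iBu2AlH, Wittig, MnO2).
2. Key disconnection: the carbocycle C5–C6–C7–C8–C9–C10 is opened at C9–C10 and C7–C8. This is a radical [4+2] annulation of bromo lactone 18 with the two-carbon enol ether 19 (C9=C8–OSi), ended by intramolecular allyl transfer from a 2-(stannylmethyl)acrylate (C7=C11–C13–Sn).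
3. Enabling feature: with C1 as a carbonyl, C10 is an α-acyl radical site 1,4-related to the C8 oxygen, and C8–O is homoallylic to the C11=C13 methylene. The temporary six-membered lactone ring (O–C1–C10–C5–C4–C15) fixes the reacting face of C10 and makes the new ring trans-fused.
4. 18 comes from lactone 11 (Johnson–Claisen/lactonisation of the 2-alkylidene-1,3-diol 7, C5 set from C6), bromination, and HWE attachment of the stannyl acrylate. 7 comes from methyl (S)-glycerate acetonide 1 (C6 from the chiral pool).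
5. Ring order: temporary δ-lactone (step 6) → carbocycle (step 12) → δ-lactone opened (steps 14–15) → γ-lactone (step 22).

Key step: step 12

Numbering: atoms are named by the elemane numbering of the target (C1=C2 vinyl and C14 methyl on C10; ring C5–C10; C11(=C13)–C12 lactone; C4(=C3)–C15 aldehyde).
Assumption: the C10 epimers of 10–18 and the E/Z isomers of 18 are carried as mixtures, because C10 becomes a planar radical and C7/C11 are re-set in step 12.

Step 1
Reactants: 1 methyl (4S)-2,2-dimethyl-1,3-dioxolane-4-carboxylate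
Product: 2 methyl (2S)-2,3-dihydroxypropanoate
Conditions: AcOH/H2O (4:1), 45 °C
Reagents that add atoms: none
Why: Acid hydrolysis of the isopropylidene ketal frees the diol without touching the methyl ester or the stereocentre (acetal hydrolysis).

Step 2
Reactants: 2 methyl (2S)-2,3-dihydroxypropanoate
Product: 3 methyl (2S)-2,3-bis(tert-butyldimethylsilyloxy)propanoate
Conditions: TBSCl (2.4 equiv), imidazole, DMF, 0 °C → rt
Reagents that add atoms: tert-butyldimethylsilyl chloride, CC(C)(C)[Si](C)(C)Cl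
Why: Imidazole-promoted silyl ether formation protects both hydroxyls and leaves the stereocentre untouched.

Step 3
Reactants: 3 methyl (2S)-2,3-bis(tert-butyldimethylsilyloxy)propanoate
Product: 4 (2S)-2,3-bis(tert-butyldimethylsilyloxy)propanal
Conditions: iBu2AlH (1.1 equiv), CH2Cl2, −78 °C
Reagents that add atoms: none
Why: Partial ester reduction stops at the aluminium hemiacetal at −78 °C, so the α-silyloxy aldehyde (future C5–C6–C7) should form without epimerisation (DIBAL-H ester-to-aldehyde reduction).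

Step 4
Reactants: 4 (2S)-2,3-bis(tert-butyldimethylsilyloxy)propanal; 5 dimethyl malonate
Product: 6 dimethyl 2-[(2R)-2,3-bis(tert-butyldimethylsilyloxy)propylidene]malonate
Conditions: TiCl4, pyridine, THF, 0 °C → rt
Reagents that add atoms: none
Why: The TiCl4/pyridine Knoevenagel condensation runs under buffered, non-enolising conditions, so the α-silyloxy stereocentre (C6) should be kept.

Step 5
Reactants: 6 dimethyl 2-[(2R)-2,3-bis(tert-butyldimethylsilyloxy)propylidene]malonate
Product: 7 2-[(2R)-2,3-bis(tert-butyldimethylsilyloxy)propylidene]propane-1,3-diol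
Conditions: iBu2AlH (5 equiv), CH2Cl2, −78 → 0 °C
Reagents that add atoms: none
Why: Excess iBu2AlH reduces both conjugated esters in the 1,2-sense to give the 2-alkylidene-1,3-diol (ester reduction).

Step 6
Reactants: 7 2-[(2R)-2,3-bis(tert-butyldimethylsilyloxy)propylidene]propane-1,3-diol; 8 triethyl orthopropionate
Product: 11 (4R)-4-[(1R)-1,2-bis(tert-butyldimethylsilyloxy)ethyl]-3-methyl-5-methylidenetetrahydro-2H-pyran-2-one (C3 epimers), via mixed ketene acetal 9 (not isolated), via hydroxy ester 10 (not isolated)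
Conditions: 8 (1.5 equiv), EtCO2H (cat.), xylene, 140 °C, EtOH distilled off
Reagents that add atoms: none
Why: Johnson–Claisen rearrangement of the ketene acetal through a chair transition state followed by lactonisation of the δ-hydroxy ester should give the lactone, with C5 set by attack anti to the C6–O bond while C6–H eclipses the trisubstituted alkene (allylic 1,3-strain); C10 is deliberately left uncontrolled.

Step 7
Reactants: 11 (4R)-4-[(1R)-1,2-bis(tert-butyldimethylsilyloxy)ethyl]-3-methyl-5-methylidenetetrahydro-2H-pyran-2-one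
Product: 12 (4R)-3-bromo-4-[(1R)-1,2-bis(tert-butyldimethylsilyloxy)ethyl]-3-methyl-5-methylidenetetrahydro-2H-pyran-2-one (C3 epimers)
Conditions: LiN(iPr)2, THF, −78 °C; then NBS, −78 °C
Reagents that add atoms: N-bromosuccinimide, O=C1CCC(=O)N1Br
Why: Electrophilic bromination of the lithium lactone enolate (α-halogenation) installs the radical precursor at C10, whose configuration is irrelevant because it becomes a planar radical.

Step 8
Reactants: 12 (4R)-3-bromo-4-[(1R)-1,2-bis(tert-butyldimethylsilyloxy)ethyl]-3-methyl-5-methylidenetetrahydro-2H-pyran-2-one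
Product: 13 (4R)-3-bromo-4-[(1R)-1-(tert-butyldimethylsilyloxy)-2-hydroxyethyl]-3-methyl-5-methylidenetetrahydro-2H-pyran-2-one
Conditions: HF·pyridine, pyridine, THF, 0 °C
Reagents that add atoms: none
Why: Buffered fluoride cleaves the less hindered primary TBS ether selectively (chemoselective desilylation), and the C6 oxygen stays protected so the δ-lactone cannot translactonise.

Step 9
Reactants: 13 (4R)-3-bromo-4-[(1R)-1-(tert-butyldimethylsilyloxy)-2-hydroxyethyl]-3-methyl-5-methylidenetetrahydro-2H-pyran-2-one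
Product: 14 (2R)-2-[(4R)-3-bromo-3-methyl-5-methylidene-2-oxotetrahydro-2H-pyran-4-yl]-2-(tert-butyldimethylsilyloxy)acetaldehyde
Conditions: Dess–Martin periodinane, NaHCO3, CH2Cl2, 0 °C → rt
Reagents that add atoms: none
Why: Buffered Dess–Martin oxidation should give the α-silyloxy aldehyde (C7) without epimerisation at C6.

Step 10
Reactants: 15 tert-butyl 2-(diethoxyphosphoryl)acetate; 16 tributyl(iodomethyl)stannane
Product: 17 tert-butyl 2-(diethoxyphosphoryl)-3-(tributylstannyl)propanoate
Conditions: NaH, THF/DMF, 0 °C → rt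
Reagents that add atoms: none
Why: SN2 alkylation of the sodium phosphonoacetate by the primary iodide gives the α-(stannylmethyl) phosphonate (phosphonate alkylation).

Step 11
Reactants: 14 (2R)-2-[(4R)-3-bromo-3-methyl-5-methylidene-2-oxotetrahydro-2H-pyran-4-yl]-2-(tert-butyldimethylsilyloxy)acetaldehyde; 17 tert-butyl 2-(diethoxyphosphoryl)-3-(tributylstannyl)propanoate
Product: 18 tert-butyl (4S)-4-[(4R)-3-bromo-3-methyl-5-methylidene-2-oxotetrahydro-2H-pyran-4-yl]-4-(tert-butyldimethylsilyloxy)-2-[(tributylstannyl)methyl]but-2-enoate (E/Z mixture)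
Conditions: 17, NaH, THF, 0 °C; then 14, −20 °C → rt
Reagents that add atoms: none
Why: Horner–Wadsworth–Emmons olefination builds the 2-(stannylmethyl)acrylate on C7, and its E/Z ratio does not matter because C7 becomes sp3 and C11 loses tin in step 12.

Step 12
Reactants: 18 tert-butyl (4S)-4-[(4R)-3-bromo-3-methyl-5-methylidene-2-oxotetrahydro-2H-pyran-4-yl]-4-(tert-butyldimethylsilyloxy)-2-[(tributylstannyl)methyl]but-2-enoate; 19 trimethyl(vinyloxy)silane
Product: 21 tert-butyl 2-[(4aS,5R,6R,7S,8aR)-5-(tert-butyldimethylsilyloxy)-7-hydroxy-8a-methyl-4-methylidene-1-oxooctahydro-1H-isochromen-6-yl]prop-2-enoate, via trimethylsilyl ether 20 (not isolated)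
Conditions: 19 (15 equiv), AIBN (0.3 equiv, in portions), K2CO3 (solid), PhH (0.02 M), 80 °C, sealed tube; then 1 M HCl, THF, 0 °C
Reagents that add atoms: none
Why: Proposed new method: Bu3Sn• (from AIBN-initiated fragmentation) abstracts bromine from 18 to give the planar, electrophilic tertiary α-acyl radical at C10, which adds to the CH2 terminus of the electron-rich enol ether 19; the resulting nucleophilic α-siloxy radical at C8 closes the carbocycle by 6-exo-trig attack on C7 of the electron-poor 2-(stannylmethyl)acrylate, and β-scission of the C13–Sn bond gives the C11=C13 methylene and returns Bu3Sn• to the chain. The closest known reaction type is the three-component radical coupling of an α-halo carbonyl compound, an electron-rich alkene and an allylstannane (Keck-type allyl transfer), here with the allyl transfer made intramolecular so that it becomes a [4+2] annulation. C10 is set by the temporary δ-lactone, because the radical is attacked on the ring face anti to the C5 substituent, which places C9 trans to C6 and makes the new ring trans-fused. C8 and C7 are set in the chair transition state of the ring closure, where the OTMS group must be equatorial to avoid the axial C10 methyl, the C6–OTBS is equatorial and the acrylate unit on C7 takes the equatorial position. The step needs the C10 radical to react intermolecularly first, which the substrate secures because its own alkenes are reachable only through 3-exo, 4-exo, 4-endo or 5-endo modes and the alternating polarity matches each radical with its partner.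

Step 13
Reactants: 21 tert-butyl 2-[(4aS,5R,6R,7S,8aR)-5-(tert-butyldimethylsilyloxy)-7-hydroxy-8a-methyl-4-methylidene-1-oxooctahydro-1H-isochromen-6-yl]prop-2-enoate
Product: 22 tert-butyl 2-[(4aS,5R,6R,7S,8aR)-5-(tert-butyldimethylsilyloxy)-8a-methyl-4-methylidene-1-oxo-7-(triethylsilyloxy)octahydro-1H-isochromen-6-yl]prop-2-enoate
Conditions: Et3SiCl, imidazole, DMF, 0 °C → rt
Reagents that add atoms: chlorotriethylsilane, CC[Si](Cl)(CC)CC
Why: Silyl ether formation masks the C8 hydroxyl so that its alkoxide cannot lactonise onto the C12 ester under the basic conditions of step 15.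

Step 14
Reactants: 22 tert-butyl 2-[(4aS,5R,6R,7S,8aR)-5-(tert-butyldimethylsilyloxy)-8a-methyl-4-methylidene-1-oxo-7-(triethylsilyloxy)octahydro-1H-isochromen-6-yl]prop-2-enoate
Product: 23 tert-butyl 2-[(4aS,5R,6R,7S,8aR)-5-(tert-butyldimethylsilyloxy)-1-hydroxy-8a-methyl-4-methylidene-7-(triethylsilyloxy)octahydro-1H-isochromen-6-yl]prop-2-enoate (C1 anomers)
Conditions: iBu2AlH (1.2 equiv), CH2Cl2, −78 °C
Reagents that add atoms: none
Why: The lactone carbonyl should be far more electrophilic than the hindered, conjugated tert-butyl ester, and its aluminium hemiacetal is stable at −78 °C (lactone-to-lactol reduction).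

Step 15
Reactants: 23 tert-butyl 2-[(4aS,5R,6R,7S,8aR)-5-(tert-butyldimethylsilyloxy)-1-hydroxy-8a-methyl-4-methylidene-7-(triethylsilyloxy)octahydro-1H-isochromen-6-yl]prop-2-enoate
Product: 24 tert-butyl (5R,6R,7R,8S,10S)-6-(tert-butyldimethylsilyloxy)-15-hydroxy-8-(triethylsilyloxy)elema-1,3,11(13)-trien-12-oate
Conditions: Ph3PCH3Br, KOtBu, THF, 0 °C → rt
Reagents that add atoms: methyltriphenylphosphonium bromide (as its ylide), [Br-].C[P+](c1ccccc1)(c1ccccc1)c1ccccc1
Why: Wittig methylenation of the open hydroxy aldehyde form of the lactol creates the C1=C2 vinyl group on the quaternary C10 and frees the C15 allylic alcohol.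

Step 16
Reactants: 24 tert-butyl (5R,6R,7R,8S,10S)-6-(tert-butyldimethylsilyloxy)-15-hydroxy-8-(triethylsilyloxy)elema-1,3,11(13)-trien-12-oate
Product: 25 tert-butyl (5R,6R,7R,8S,10S)-6-(tert-butyldimethylsilyloxy)-15-oxo-8-(triethylsilyloxy)elema-1,3,11(13)-trien-12-oate
Conditions: MnO2 (activated), CH2Cl2, rt
Reagents that add atoms: none
Why: MnO2 oxidises the primary allylic alcohol to the 2-substituted acrolein (allylic oxidation) while the C6 oxygen is still silylated, so no lactol can form at C15.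

Step 17
Reactants: 25 tert-butyl (5R,6R,7R,8S,10S)-6-(tert-butyldimethylsilyloxy)-15-oxo-8-(triethylsilyloxy)elema-1,3,11(13)-trien-12-oate
Product: 26 tert-butyl (5R,6R,7R,8S,10S)-6-(tert-butyldimethylsilyloxy)-8-hydroxy-15-oxoelema-1,3,11(13)-trien-12-oate
Conditions: HF·pyridine, pyridine, THF, 0 °C
Reagents that add atoms: none
Why: Buffered fluoride removes the triethylsilyl ether much faster than the hindered secondary TBS ether (chemoselective desilylation), freeing only the C8 hydroxyl.

Step 18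
Reactants: 27 2-[(4R)-2,2-dimethyl-1,3-dioxolan-4-yl]ethan-1-ol
Product: 28 2-[(4R)-2,2-dimethyl-1,3-dioxolan-4-yl]acetaldehyde
Conditions: Dess–Martin periodinane, NaHCO3, CH2Cl2, rt
Reagents that add atoms: none
Why: Dess–Martin oxidation of the primary alcohol gives the aldehyde without affecting the acetonide or its stereocentre.

Step 19
Reactants: 28 2-[(4R)-2,2-dimethyl-1,3-dioxolan-4-yl]acetaldehyde
Product: 29 2-[(4R)-2,2-dimethyl-1,3-dioxolan-4-yl]prop-2-enal
Conditions: aq. CH2O (37%), pyrrolidine (10 mol %), EtCO2H (10 mol %), iPrOH, 45 °C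
Reagents that add atoms: formaldehyde, C=O
Why: Amine-catalysed Mannich condensation and elimination (α-methylenation of an aldehyde) installs the methylene next to the stereocentre, which carries no acidic hydrogen afterwards.

Step 20
Reactants: 29 2-[(4R)-2,2-dimethyl-1,3-dioxolan-4-yl]prop-2-enal
Product: 30 2-[(4R)-2,2-dimethyl-1,3-dioxolan-4-yl]prop-2-enoic acid
Conditions: NaClO2, NaH2PO4, 2-methyl-2-butene, tBuOH/H2O, rt
Reagents that add atoms: sodium chlorite, [Na+].[O-]Cl=O
Why: Pinnick oxidation converts the enal into the acrylic acid at mildly acidic pH, which the acetonide tolerates.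

Step 21
Reactants: 26 tert-butyl (5R,6R,7R,8S,10S)-6-(tert-butyldimethylsilyloxy)-8-hydroxy-15-oxoelema-1,3,11(13)-trien-12-oate; 30 2-[(4R)-2,2-dimethyl-1,3-dioxolan-4-yl]prop-2-enoic acid
Product: 32 tert-butyl (5R,6R,7R,8S,10S)-6-(tert-butyldimethylsilyloxy)-8-{2-[(4R)-2,2-dimethyl-1,3-dioxolan-4-yl]prop-2-enoyloxy}-15-oxoelema-1,3,11(13)-trien-12-oate, via mixed anhydride 31 (not isolated)
Conditions: 30, 2,4,6-trichlorobenzoyl chloride, Et3N, THF, rt; then 26, DMAP, PhMe, rt
Reagents that add atoms: none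
Why: Yamaguchi esterification acylates the only free hydroxyl (equatorial C8–OH) with retention, since the C–O bond at C8 is not broken.

Step 22
Reactants: 32 tert-butyl (5R,6R,7R,8S,10S)-6-(tert-butyldimethylsilyloxy)-8-{2-[(4R)-2,2-dimethyl-1,3-dioxolan-4-yl]prop-2-enoyloxy}-15-oxoelema-1,3,11(13)-trien-12-oate
Product: 34 (5R,6R,7R,8S,10S)-8-[(3R)-3,4-dihydroxy-2-methylidenebutanoyloxy]-15-oxoelema-1,3,11(13)-trien-12,6-olide (target), via seco acid 33 (not isolated)
Conditions: CF3CO2H/CH2Cl2/H2O (10:10:1), 0 °C → rt; then evaporation from PhMe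
Reagents that add atoms: none
Why: Acidolysis should cleave the tert-butyl ester, the C6 TBS ether and the acetonide, and the resulting trans-diequatorial γ-hydroxy acid should close to the 6,12-lactone under the same acid (Fischer-type lactonisation) with no stereocentre touched.

**Compound list**
1 | methyl (4S)-2,2-dimethyl-1,3-dioxolane-4-carboxylate | COC(=O)[C@@H]1COC(C)(C)O1 | starting material
2 | methyl (2S)-2,3-dihydroxypropanoate | COC(=O)[C@@H](O)CO | intermediate
3 | methyl (2S)-2,3-bis(tert-butyldimethylsilyloxy)propanoate | COC(=O)[C@@H](O[Si](C)(C)C(C)(C)C)CO[Si](C)(C)C(C)(C)C | intermediate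
4 | (2S)-2,3-bis(tert-butyldimethylsilyloxy)propanal | O=C[C@@H](O[Si](C)(C)C(C)(C)C)CO[Si](C)(C)C(C)(C)C | intermediate
5 | dimethyl malonate | COC(=O)CC(=O)OC | starting material
6 | dimethyl 2-[(2R)-2,3-bis(tert-butyldimethylsilyloxy)propylidene]malonate | COC(=O)C(=C[C@@H](O[Si](C)(C)C(C)(C)C)CO[Si](C)(C)C(C)(C)C)C(=O)OC | intermediate
7 | 2-[(2R)-2,3-bis(tert-butyldimethylsilyloxy)propylidene]propane-1,3-diol | OCC(CO)=C[C@@H](O[Si](C)(C)C(C)(C)C)CO[Si](C)(C)C(C)(C)C | intermediate
8 | triethyl orthopropionate | CCC(OCC)(OCC)OCC | starting material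
9 | mixed ketene acetal (1-ethoxyprop-1-enyl ether of 7 at one CH2OH; not isolated) | CC=C(OCC)OCC(CO)=C[C@@H](O[Si](C)(C)C(C)(C)C)CO[Si](C)(C)C(C)(C)C | intermediate
10 | ethyl (3R)-3-[(1R)-1,2-bis(tert-butyldimethylsilyloxy)ethyl]-4-(hydroxymethyl)-2-methylpent-4-enoate (C2 epimers; not isolated) | CCOC(=O)C(C)[C@@H]([C@@H](O[Si](C)(C)C(C)(C)C)CO[Si](C)(C)C(C)(C)C)C(=C)CO | intermediate
11 | (4R)-4-[(1R)-1,2-bis(tert-butyldimethylsilyloxy)ethyl]-3-methyl-5-methylidenetetrahydro-2H-pyran-2-one (C3 epimers) | O=C1OCC(=C)[C@H]([C@@H](O[Si](C)(C)C(C)(C)C)CO[Si](C)(C)C(C)(C)C)C1C | intermediate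
12 | (4R)-3-bromo-4-[(1R)-1,2-bis(tert-butyldimethylsilyloxy)ethyl]-3-methyl-5-methylidenetetrahydro-2H-pyran-2-one (C3 epimers) | O=C1OCC(=C)[C@H]([C@@H](O[Si](C)(C)C(C)(C)C)CO[Si](C)(C)C(C)(C)C)C1(C)Br | intermediate
13 | (4R)-3-bromo-4-[(1R)-1-(tert-butyldimethylsilyloxy)-2-hydroxyethyl]-3-methyl-5-methylidenetetrahydro-2H-pyran-2-one | O=C1OCC(=C)[C@H]([C@@H](O[Si](C)(C)C(C)(C)C)CO)C1(C)Br | intermediate
14 | (2R)-2-[(4R)-3-bromo-3-methyl-5-methylidene-2-oxotetrahydro-2H-pyran-4-yl]-2-(tert-butyldimethylsilyloxy)acetaldehyde | O=C1OCC(=C)[C@H]([C@@H](O[Si](C)(C)C(C)(C)C)C=O)C1(C)Br | intermediate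
15 | tert-butyl 2-(diethoxyphosphoryl)acetate | CCOP(=O)(CC(=O)OC(C)(C)C)OCC | starting material
16 | tributyl(iodomethyl)stannane | CCCC[Sn](CCCC)(CCCC)CI | starting material
17 | tert-butyl 2-(diethoxyphosphoryl)-3-(tributylstannyl)propanoate | CCOP(=O)(OCC)C(C[Sn](CCCC)(CCCC)CCCC)C(=O)OC(C)(C)C | intermediate
18 | tert-butyl (4S)-4-[(4R)-3-bromo-3-methyl-5-methylidene-2-oxotetrahydro-2H-pyran-4-yl]-4-(tert-butyldimethylsilyloxy)-2-[(tributylstannyl)methyl]but-2-enoate (E/Z mixture, C3-bromo epimers) | O=C1OCC(=C)[C@H]([C@@H](O[Si](C)(C)C(C)(C)C)C=C(C[Sn](CCCC)(CCCC)CCCC)C(=O)OC(C)(C)C)C1(C)Br | intermediate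
19 | trimethyl(vinyloxy)silane | C=CO[Si](C)(C)C | starting material
20 | trimethylsilyl ether of 21 (not isolated) | O=C1OCC(=C)[C@@H]2[C@@H](O[Si](C)(C)C(C)(C)C)[C@H](C(=C)C(=O)OC(C)(C)C)[C@@H](O[Si](C)(C)C)C[C@@]12C | intermediate
21 | tert-butyl 2-[(4aS,5R,6R,7S,8aR)-5-(tert-butyldimethylsilyloxy)-7-hydroxy-8a-methyl-4-methylidene-1-oxooctahydro-1H-isochromen-6-yl]prop-2-enoate | O=C1OCC(=C)[C@@H]2[C@@H](O[Si](C)(C)C(C)(C)C)[C@H](C(=C)C(=O)OC(C)(C)C)[C@@H](O)C[C@@]12C | intermediate
22 | tert-butyl 2-[(4aS,5R,6R,7S,8aR)-5-(tert-butyldimethylsilyloxy)-8a-methyl-4-methylidene-1-oxo-7-(triethylsilyloxy)octahydro-1H-isochromen-6-yl]prop-2-enoate | O=C1OCC(=C)[C@@H]2[C@@H](O[Si](C)(C)C(C)(C)C)[C@H](C(=C)C(=O)OC(C)(C)C)[C@@H](O[Si](CC)(CC)CC)C[C@@]12C | intermediate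
23 | tert-butyl 2-[(4aS,5R,6R,7S,8aR)-5-(tert-butyldimethylsilyloxy)-1-hydroxy-8a-methyl-4-methylidene-7-(triethylsilyloxy)octahydro-1H-isochromen-6-yl]prop-2-enoate (C1 anomers) | OC1OCC(=C)[C@@H]2[C@@H](O[Si](C)(C)C(C)(C)C)[C@H](C(=C)C(=O)OC(C)(C)C)[C@@H](O[Si](CC)(CC)CC)C[C@@]12C | intermediate
24 | tert-butyl (5R,6R,7R,8S,10S)-6-(tert-butyldimethylsilyloxy)-15-hydroxy-8-(triethylsilyloxy)elema-1,3,11(13)-trien-12-oate | C=C[C@]1(C)C[C@H](O[Si](CC)(CC)CC)[C@@H](C(=C)C(=O)OC(C)(C)C)[C@H](O[Si](C)(C)C(C)(C)C)[C@H]1C(=C)CO | intermediate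
25 | tert-butyl (5R,6R,7R,8S,10S)-6-(tert-butyldimethylsilyloxy)-15-oxo-8-(triethylsilyloxy)elema-1,3,11(13)-trien-12-oate | C=C[C@]1(C)C[C@H](O[Si](CC)(CC)CC)[C@@H](C(=C)C(=O)OC(C)(C)C)[C@H](O[Si](C)(C)C(C)(C)C)[C@H]1C(=C)C=O | intermediate
26 | tert-butyl (5R,6R,7R,8S,10S)-6-(tert-butyldimethylsilyloxy)-8-hydroxy-15-oxoelema-1,3,11(13)-trien-12-oate | C=C[C@]1(C)C[C@H](O)[C@@H](C(=C)C(=O)OC(C)(C)C)[C@H](O[Si](C)(C)C(C)(C)C)[C@H]1C(=C)C=O | intermediate
27 | 2-[(4R)-2,2-dimethyl-1,3-dioxolan-4-yl]ethan-1-ol | OCC[C@@H]1COC(C)(C)O1 | starting material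
28 | 2-[(4R)-2,2-dimethyl-1,3-dioxolan-4-yl]acetaldehyde | O=CC[C@@H]1COC(C)(C)O1 | intermediate
29 | 2-[(4R)-2,2-dimethyl-1,3-dioxolan-4-yl]prop-2-enal | O=CC(=C)[C@@H]1COC(C)(C)O1 | intermediate
30 | 2-[(4R)-2,2-dimethyl-1,3-dioxolan-4-yl]prop-2-enoic acid | OC(=O)C(=C)[C@@H]1COC(C)(C)O1 | intermediate
31 | mixed anhydride of 30 and 2,4,6-trichlorobenzoic acid (not isolated) | O=C(OC(=O)C(=C)[C@@H]1COC(C)(C)O1)c1c(Cl)cc(Cl)cc1Cl | intermediate
32 | tert-butyl (5R,6R,7R,8S,10S)-6-(tert-butyldimethylsilyloxy)-8-{2-[(4R)-2,2-dimethyl-1,3-dioxolan-4-yl]prop-2-enoyloxy}-15-oxoelema-1,3,11(13)-trien-12-oate | C=C[C@]1(C)C[C@H](OC(=O)C(=C)[C@@H]2COC(C)(C)O2)[C@@H](C(=C)C(=O)OC(C)(C)C)[C@H](O[Si](C)(C)C(C)(C)C)[C@H]1C(=C)C=O | intermediate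
33 | seco acid: 8-[(3R)-3,4-dihydroxy-2-methylidenebutanoyloxy]-6-hydroxy-15-oxoelema-1,3,11(13)-trien-12-oic acid, ring stereocentres as in 32 (not isolated) | C=C[C@]1(C)C[C@H](OC(=O)C(=C)[C@@H](O)CO)[C@@H](C(=C)C(O)=O)[C@H](O)[C@H]1C(=C)C=O | intermediate
34 | (5R,6R,7R,8S,10S)-8-[(3R)-3,4-dihydroxy-2-methylidenebutanoyloxy]-15-oxoelema-1,3,11(13)-trien-12,6-olide | C=C[C@]1(C)C[C@H](OC(=O)C(=C)[C@@H](O)CO)[C@H]2C(=C)C(=O)O[C@@H]2[C@H]1C(=C)C=O | target

Total step count: 22. Longest linear sequence: 18 steps (steps 1–9, 11–17, 21, 22).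

**Steps most likely to fail**

Step 12 (proposed new method). The hindered tertiary C10 radical may add too slowly to the enol ether, so that intermolecular allyl transfer between two molecules of 18 or chain termination takes over. The C8 radical may also close in the 6-endo sense onto the C4 methylene, or facial control at C10 may erode. The fallback separates the two bond formations with known reactions, sets out from 12 and comes back at 21. Radical alkylation of enol silane 19 by 12 (Et3B, air, PhH, rt), again anti to the C5 substituent, should give the lactone aldehyde F1. Acetalisation (HC(OMe)3, PPTS, MeOH) gives the dimethyl acetal F2. HF·pyridine frees the primary alcohol F3, and Dess–Martin oxidation gives the C7 aldehyde F4. HWE olefination with 17 (NaH, THF) gives the allylstannane acetal F5, and mild hydrolysis (PPTS, acetone/H2O) gives the allylstannane aldehyde F6. BF3·OEt2 (CH2Cl2, −78 °C) then promotes the intramolecular allylstannane–aldehyde addition through the same all-equatorial chair and returns to 21.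

Step 14. The hydride may also attack the tert-butyl enoate, or the lactol may be over-reduced to the diol. The fallback sets out from 22 and comes back at 23. Aminolysis of the lactone with Me(MeO)NH·HCl/AlMe3 (CH2Cl2, 0 °C → rt) should give the Weinreb amide F7 with the free C15 alcohol. Cp2Zr(H)Cl (THF, rt) then reduces the amide selectively to the aldehyde, which closes to lactol 23.

Step 6. Facial selectivity at C5 may be incomplete at 140 °C, and the allylic alcohol of hydroxy ester 10 may undergo a second rearrangement before it lactonises. The fallback sets out from 7 and comes back at 11. Mono-acylation (EtCOCl, pyridine, CH2Cl2, −20 °C) gives the mono-propionate F8 (both regioisomers converge). Ireland–Claisen rearrangement (LiN(iPr)2, Me3SiCl, THF, −78 °C → rt, free hydroxyl silylated in situ, acidic work-up) gives the hydroxy acid F9 under the same allylic-strain control at low temperature. Lactonisation (EDC·HCl, DMAP, CH2Cl2) returns to 11.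

**Further compounds**
F1 | step 12 | lactone aldehyde: 2-[(3R,4S)-4-[(1R)-1,2-bis(tert-butyldimethylsilyloxy)ethyl]-3-methyl-5-methylidene-2-oxotetrahydro-2H-pyran-3-yl]acetaldehyde (C10 as in the target) | O=C1OCC(=C)[C@H]([C@@H](O[Si](C)(C)C(C)(C)C)CO[Si](C)(C)C(C)(C)C)[C@@]1(C)CC=O
F2 | step 12 | dimethyl acetal of F1 | O=C1OCC(=C)[C@H]([C@@H](O[Si](C)(C)C(C)(C)C)CO[Si](C)(C)C(C)(C)C)[C@@]1(C)CC(OC)OC
F3 | step 12 | primary alcohol from F2 (C7–OH free, C6–OTBS kept) | O=C1OCC(=C)[C@H]([C@@H](O[Si](C)(C)C(C)(C)C)CO)[C@@]1(C)CC(OC)OC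
F4 | step 12 | C7 aldehyde from F3 | O=C1OCC(=C)[C@H]([C@@H](O[Si](C)(C)C(C)(C)C)C=O)[C@@]1(C)CC(OC)OC
F5 | step 12 | allylstannane acetal (tert-butyl 2-[(tributylstannyl)methyl]but-2-enoate on C6, E/Z mixture) | O=C1OCC(=C)[C@H]([C@@H](O[Si](C)(C)C(C)(C)C)C=C(C[Sn](CCCC)(CCCC)CCCC)C(=O)OC(C)(C)C)[C@@]1(C)CC(OC)OC
F6 | step 12 | allylstannane aldehyde from F5 | O=C1OCC(=C)[C@H]([C@@H](O[Si](C)(C)C(C)(C)C)C=C(C[Sn](CCCC)(CCCC)CCCC)C(=O)OC(C)(C)C)[C@@]1(C)CC=O
F7 | step 14 | Weinreb amide: tert-butyl 6-(tert-butyldimethylsilyloxy)-15-hydroxy-1-[methoxy(methyl)amino]-1-oxo-8-(triethylsilyloxy)-2-norelema-3,11(13)-dien-12-oate (ring stereocentres as in 22) | CON(C)C(=O)[C@]1(C)C[C@H](O[Si](CC)(CC)CC)[C@@H](C(=C)C(=O)OC(C)(C)C)[C@H](O[Si](C)(C)C(C)(C)C)[C@H]1C(=C)CO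
F8 | step 6 | mono-propionate of diol 7 | CCC(=O)OCC(CO)=C[C@@H](O[Si](C)(C)C(C)(C)C)CO[Si](C)(C)C(C)(C)C
F9 | step 6 | (3R)-3-[(1R)-1,2-bis(tert-butyldimethylsilyloxy)ethyl]-4-(hydroxymethyl)-2-methylpent-4-enoic acid (C2 epimers) | OC(=O)C(C)[C@@H]([C@@H](O[Si](C)(C)C(C)(C)C)CO[Si](C)(C)C(C)(C)C)C(=C)CO
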